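**Retrosynthetic overview**
1. Target ⇐ global desilylation ⇐ Suzuki–Miyaura union of a spirocyclic enol triflate with a (1E,3Z)-dienylboronate; the boronate comes from syn-carbocupration of a 4-silyloxybut-2-ynoate, then ester → enal → enyne.
2. Z-enal on the cyclohexane ⇐ isomerisation of a 2-substituted acrolein ⇐ SeO2 oxidation of the isopropenyl group inherited from carvone.
3. Cyclopentane (the only ring built, formed second) ⇐ reductive aldol cyclisation of an enone–aldehyde ⇐ cross-metathesis of an allyl group with methyl vinyl ketone.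
4. Quaternary spiro carbon carrying CHO and allyl (key bond) ⇐ Claisen rearrangement of an allyl enol ether ⇐ Wittig olefination of an epoxy ketone.
5. Epoxy ketone ⇐ epoxidation and α′-alkylation of (S)-(+)-carvone, which supplies the cyclohexane ring (first ring, bought) and relays all stereochemistry.

Assumption: the target is taken exactly as the SMILES defines it, i.e. (1S,2R,5S,6S,10R) in spiro[4.5]decane numbering with a 3E,5Z triene and a Z enal; compounds labelled starting material are taken as purchasable.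

**Route**

Step 1
Reactants: 1 (S)-(+)-carvone; 2 tert-butyl(3-iodopropoxy)dimethylsilane
Product: 4 trans-6-(3-silyloxypropyl)carvone, via lithium dienolate 3 (not isolated)
Conditions: LiN(iPr)2, THF, −78 °C; then 2, DMPU, −78 → 0 °C
Reagents that add atoms: none
Why: Kinetic α′-deprotonation gives the cross-conjugated dienolate, whose SN2 alkylation occurs anti to the adjacent isopropenyl group and so sets C6 trans to it (enolate alkylation).

Step 2
Reactants: 4 trans-6-(3-silyloxypropyl)carvone
Product: 5 epoxy ketone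
Conditions: H2O2 (30 % aq), NaOH (cat.), MeOH, 0 °C
Reagents that add atoms: hydrogen peroxide, OO
Why: Weitz–Scheffer nucleophilic epoxidation, in which hydroperoxide adds axially to C3 anti to the C5 isopropenyl group and the enolate closes on the same face, so the oxirane oxygen (the future tertiary carbinol oxygen) lies trans to isopropenyl and cis to the side chain.

Step 3
Reactants: 6 allyl chloromethyl ether
Product: 7 [(allyloxy)methyl]triphenylphosphonium chloride
Conditions: PPh3, toluene, 50 °C
Reagents that add atoms: triphenylphosphine, c1ccc(cc1)P(c1ccccc1)c1ccccc1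
Why: SN2 quaternisation of the reactive α-chloro ether by the phosphine gives the Wittig salt; no stereocentre is involved.

Step 4
Reactants: 5 epoxy ketone; 7 [(allyloxy)methyl]triphenylphosphonium chloride
Product: 9 allyl enol ether (E/Z mixture), via phosphorus ylide 8 (not isolated)
Conditions: KN(SiMe3)2, THF, 0 °C; then 5, 0 → 50 °C
Reagents that add atoms: none
Why: Wittig olefination of the ketone by the alkoxymethylene ylide gives the allyl enol ether; the E/Z ratio is irrelevant because both isomers present the same ring carbon to the coming rearrangement.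

Step 5
Reactants: 9 allyl enol ether
Product: 10 quaternary epoxy aldehyde
Conditions: o-xylene, iPr2NEt (0.1 equiv), 145 °C, sealed tube
Reagents that add atoms: none
Why: Claisen [3,3]-sigmatropic rearrangement forms the C–C bond of the quaternary carbon, the allyl terminus being delivered to the ring face opposite the oxirane oxygen and the neighbouring silyloxypropyl branch, which fixes the future spiro centre with CHO cis to the oxirane oxygen.

Step 6
Reactants: 10 quaternary epoxy aldehyde
Product: 11 diol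
Conditions: LiBHEt3 (4 equiv), THF, 0 → 65 °C; H2O work-up
Reagents that add atoms: none
Why: Hydride reduces the aldehyde and opens the trisubstituted epoxide by SN2 attack at its only accessible, secondary carbon, leaving the tertiary C–O bond and its configuration untouched (reductive epoxide opening).

Step 7
Reactants: 11 diol
Product: 12 hydroxy aldehyde
Conditions: TEMPO (10 mol %), PhI(OAc)2, CH2Cl2, rt
Reagents that add atoms: none
Why: Oxoammonium (TEMPO) oxidation converts only the primary neopentyl alcohol into the aldehyde; the tertiary alcohol and the alkenes are inert.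

Step 8
Reactants: 12 hydroxy aldehyde; 13 methyl vinyl ketone
Product: 14 E-enone aldehyde
Conditions: second-generation Grubbs catalyst (5 mol %), 13 (4 equiv), CH2Cl2, 40 °C
Reagents that add atoms: none
Why: Olefin cross-metathesis of the monosubstituted allyl group with excess enone gives the E-enone, while the 1,1-disubstituted isopropenyl group does not take part.

Step 9
Reactants: 14 E-enone aldehyde
Product: 15 spirocyclic cis-ketol
Conditions: [(Ph3P)CuH]6 (0.2 equiv = 1.2 equiv hydride), toluene, −40 → 0 °C; NH4Cl (aq)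
Reagents that add atoms: none
Why: Reductive aldol cyclisation in which conjugate hydride addition gives a Z copper enolate that adds to the formyl group through a closed Zimmerman–Traxler transition state (hydroxyl and acetyl cis), the formyl oxygen being held syn to the tertiary hydroxyl by hydrogen bonding or copper chelation so that both new groups sit on the cyclopentane face that carries the carbinol carbon C6.

Step 10
Reactants: 15 spirocyclic cis-ketol
Product: 16 bis(triethylsilyl) ether
Conditions: Et3SiOTf (3 equiv), 2,6-lutidine, CH2Cl2, −78 → 0 °C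
Reagents that add atoms: triethylsilyl trifluoromethanesulfonate, CC[Si](CC)(CC)OS(=O)(=O)C(F)(F)F
Why: Silylation by the silyl triflate caps the secondary and the tertiary hydroxyl so that the β-hydroxy ketone can neither undergo retro-aldol cleavage nor epimerise in the next step.

Step 11
Reactants: 16 bis(triethylsilyl) ether
Product: 18 enol triflate, via potassium enolate 17 (not isolated)
Conditions: KN(SiMe3)2, THF, −78 °C; then PhNTf2, −78 → 0 °C
Reagents that add atoms: N-phenylbis(trifluoromethanesulfonimide), O=S(=O)(N(c1ccccc1)S(=O)(=O)C(F)(F)F)C(F)(F)F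
Why: Kinetic deprotonation occurs at the methyl group and O-sulfonylation of the enolate gives the 1,1-disubstituted enol triflate without touching the α-stereocentre (enol triflate formation).

Step 12
Reactants: 18 enol triflate
Product: 20 2-substituted acrolein, via allylic alcohol 19 (not isolated)
Conditions: SeO2 (0.3 equiv), tBuOOH, CH2Cl2, rt; then MnO2, rt
Reagents that add atoms: selenium dioxide, O=[Se]=O (oxygen donor, reoxidised by tert-butyl hydroperoxide, CC(C)(C)OO)
Why: Selenium dioxide allylic oxidation (ene reaction then [2,3]-sigmatropic shift) hydroxylates the methyl of the electron-rich isopropenyl group while the electron-poor enol triflate is inert, and MnO2 takes the allylic alcohol on to the aldehyde.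

Step 13
Reactants: 20 2-substituted acrolein
Product: 21 Z-enal enol triflate
Conditions: RuHCl(CO)(PPh3)3 (5 mol %), toluene, 80 °C
Reagents that add atoms: none
Why: Ruthenium hydride addition and β-hydride elimination move the double bond into the tetrasubstituted conjugated position (olefin isomerisation), erasing the carvone-derived stereocentre, with the methyl group settling syn to the unsubstituted ring CH2 and the slim formyl group syn to the branched C10 so as to minimise allylic 1,3-strain, which is the target geometry.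

Step 14
Reactants: 22 tert-butyldimethyl(prop-2-yn-1-yloxy)silane; 23 ethyl chloroformate
Product: 25 ethyl 4-(silyloxy)but-2-ynoate, via lithium acetylide 24 (not isolated)
Conditions: nBuLi, THF, −78 °C; then 23, −78 → 0 °C
Reagents that add atoms: none
Why: The lithium acetylide is acylated by the chloroformate (addition–elimination) to give the ynoate.

Step 15
Reactants: 25 ethyl 4-(silyloxy)but-2-ynoate; 26 5-bromo-2-methylpent-2-ene
Product: 29 Z-enoate, via Grignard reagent 27 (not isolated), via organocopper reagent 28 (not isolated)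
Conditions: Mg, THF, rt; CuBr·SMe2, −78 °C; then 25, −78 °C; MeOH/NH4Cl quench at −78 °C
Reagents that add atoms: none
Why: Syn-carbocupration of the ynoate and cold protonation of the vinylcopper give the trisubstituted alkene with the ester cis to CH2OSi and H cis to the new alkyl chain (conjugate addition).

Step 16
Reactants: 29 Z-enoate
Product: 30 Z-allylic alcohol
Conditions: iBu2AlH (2.2 equiv), CH2Cl2, −78 °C
Reagents that add atoms: none
Why: The aluminium hydride reduces the conjugated ester by 1,2-addition to the allylic alcohol without touching the alkene geometry.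

Step 17
Reactants: 30 Z-allylic alcohol
Product: 31 Z-enal
Conditions: MnO2, CH2Cl2, rt
Reagents that add atoms: none
Why: MnO2 oxidises the allylic alcohol to the enal under neutral conditions that preserve the Z geometry.

Step 18
Reactants: 31 Z-enal; 32 (trimethylsilyl)diazomethane
Product: 34 Z-enyne, via lithiated silyldiazomethane 33 (not isolated)
Conditions: nBuLi, THF, −78 °C; then 31, −78 °C → rt
Reagents that add atoms: none
Why: Colvin rearrangement, in which carbonyl addition, Peterson elimination, loss of N2 and a 1,2-hydrogen shift of the alkylidene carbene give the terminal alkyne with the alkene untouched.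

Step 19
Reactants: 21 Z-enal enol triflate; 34 Z-enyne
Product: 36 tetrasilyl ether of the target, via dienylboronate 35 (not isolated)
Conditions: pinacolborane, Cp2Zr(H)Cl (10 mol %), Et3N (10 mol %), 60 °C; then 21, PdCl2(dppf) (5 mol %), K3PO4 (aq), THF, 45 °C
Reagents that add atoms: none
Why: Zirconium-catalysed syn-hydroboration of the terminal alkyne gives the E-alkenylboronate, which undergoes Suzuki–Miyaura coupling with the enol triflate with retention at both sp2 carbons to give the 3E,5Z triene.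

Step 20
Reactants: 36 tetrasilyl ether of the target
Product: 37 CNP0249558.2 (target)
Conditions: HF·pyridine, pyridine, THF, 0 °C → rt
Reagents that add atoms: none
Why: Buffered fluoride cleavage of all four silyl ethers (desilylation) leaves the enal, the triene and the allylic alcohol intact and gives the target.

**Compound list**
1 | (S)-(+)-carvone, (5S)-2-methyl-5-(prop-1-en-2-yl)cyclohex-2-en-1-one | CC(=C)[C@H]1CC=C(C)C(=O)C1 | starting material
2 | tert-butyl(3-iodopropoxy)dimethylsilane | CC(C)(C)[Si](C)(C)OCCCI | starting material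
3 | lithium (3S)-6-methyl-3-(prop-1-en-2-yl)cyclohexa-1,5-dien-1-olate | CC(=C)[C@H]1CC=C(C)C(O[Li])=C1 | intermediate
4 | (5S,6R)-6-[3-(tert-butyldimethylsilyloxy)propyl]-2-methyl-5-(prop-1-en-2-yl)cyclohex-2-en-1-one (side chain trans to isopropenyl) | CC1=CC[C@H](C(C)=C)[C@@H](CCCO[Si](C)(C)C(C)(C)C)C1=O | intermediate
5 | (1S,3R,4S,6S)-3-[3-(tert-butyldimethylsilyloxy)propyl]-1-methyl-4-(prop-1-en-2-yl)-7-oxabicyclo[4.1.0]heptan-2-one (oxirane O trans to isopropenyl) | C[C@]12O[C@H]1C[C@H](C(C)=C)[C@@H](CCCO[Si](C)(C)C(C)(C)C)C2=O | intermediate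
6 | allyl chloromethyl ether, 3-(chloromethoxy)prop-1-ene | C=CCOCCl | starting material
7 | [(allyloxy)methyl]triphenylphosphonium chloride | C=CCOC[P+](c1ccccc1)(c1ccccc1)c1ccccc1.[Cl-] | intermediate
8 | [(allyloxy)methylidene]triphenylphosphorane | C=CCOC=P(c1ccccc1)(c1ccccc1)c1ccccc1 | intermediate
9 | (1R,3R,4S,6S)-2-[(allyloxy)methylidene]-3-[3-(tert-butyldimethylsilyloxy)propyl]-1-methyl-4-(prop-1-en-2-yl)-7-oxabicyclo[4.1.0]heptane, E/Z mixture | C[C@]12O[C@H]1C[C@H](C(C)=C)[C@@H](CCCO[Si](C)(C)C(C)(C)C)C2=COCC=C | intermediate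
10 | (1R,2R,3R,4S,6S)-2-allyl-3-[3-(tert-butyldimethylsilyloxy)propyl]-1-methyl-4-(prop-1-en-2-yl)-7-oxabicyclo[4.1.0]heptane-2-carbaldehyde (CHO cis to oxirane O, allyl cis to isopropenyl) | C[C@]12O[C@H]1C[C@H](C(C)=C)[C@@H](CCCO[Si](C)(C)C(C)(C)C)[C@]2(C=O)CC=C | intermediate
11 | (1S,2S,3R,4S)-2-allyl-3-[3-(tert-butyldimethylsilyloxy)propyl]-2-(hydroxymethyl)-1-methyl-4-(prop-1-en-2-yl)cyclohexan-1-ol | C[C@]1(O)CC[C@H](C(C)=C)[C@@H](CCCO[Si](C)(C)C(C)(C)C)[C@]1(CO)CC=C | intermediate
12 | (1R,2S,5S,6R)-1-allyl-6-[3-(tert-butyldimethylsilyloxy)propyl]-2-hydroxy-2-methyl-5-(prop-1-en-2-yl)cyclohexane-1-carbaldehyde | C[C@]1(O)CC[C@H](C(C)=C)[C@@H](CCCO[Si](C)(C)C(C)(C)C)[C@]1(C=O)CC=C | intermediate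
13 | methyl vinyl ketone, but-3-en-2-one | CC(=O)C=C | starting material
14 | (1R,2S,5S,6R)-6-[3-(tert-butyldimethylsilyloxy)propyl]-2-hydroxy-2-methyl-1-[(2E)-4-oxopent-2-en-1-yl]-5-(prop-1-en-2-yl)cyclohexane-1-carbaldehyde | C[C@]1(O)CC[C@H](C(C)=C)[C@@H](CCCO[Si](C)(C)C(C)(C)C)[C@]1(C=O)C/C=C/C(C)=O | intermediate
15 | 1-[(1S,2S,5S,6S,9S,10R)-10-[3-(tert-butyldimethylsilyloxy)propyl]-1,6-dihydroxy-6-methyl-9-(prop-1-en-2-yl)spiro[4.5]decan-2-yl]ethan-1-one (1-OH and 2-acetyl cis, both on the face of C6) | CC(=O)[C@H]1CC[C@]2([C@H](CCCO[Si](C)(C)C(C)(C)C)[C@@H](C(C)=C)CC[C@]2(C)O)[C@H]1O | intermediate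
16 | 1-[(1S,2S,5S,6S,9S,10R)-10-[3-(tert-butyldimethylsilyloxy)propyl]-6-methyl-9-(prop-1-en-2-yl)-1,6-bis(triethylsilyloxy)spiro[4.5]decan-2-yl]ethan-1-one | CC(=O)[C@H]1CC[C@]2([C@H](CCCO[Si](C)(C)C(C)(C)C)[C@@H](C(C)=C)CC[C@]2(C)O[Si](CC)(CC)CC)[C@H]1O[Si](CC)(CC)CC | intermediate
17 | potassium enolate of 16 (terminal, CH2=C(OK)– on C2) | C=C(O[K])[C@H]1CC[C@]2([C@H](CCCO[Si](C)(C)C(C)(C)C)[C@@H](C(C)=C)CC[C@]2(C)O[Si](CC)(CC)CC)[C@H]1O[Si](CC)(CC)CC | intermediate
18 | 1-[(1S,2S,5S,6S,9S,10R)-10-[3-(tert-butyldimethylsilyloxy)propyl]-6-methyl-9-(prop-1-en-2-yl)-1,6-bis(triethylsilyloxy)spiro[4.5]decan-2-yl]ethenyl trifluoromethanesulfonate | C=C(OS(=O)(=O)C(F)(F)F)[C@H]1CC[C@]2([C@H](CCCO[Si](C)(C)C(C)(C)C)[C@@H](C(C)=C)CC[C@]2(C)O[Si](CC)(CC)CC)[C@H]1O[Si](CC)(CC)CC | intermediate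
19 | analogue of 18 in which the 9-substituent is 3-hydroxyprop-1-en-2-yl | C=C(OS(=O)(=O)C(F)(F)F)[C@H]1CC[C@]2([C@H](CCCO[Si](C)(C)C(C)(C)C)[C@@H](C(=C)CO)CC[C@]2(C)O[Si](CC)(CC)CC)[C@H]1O[Si](CC)(CC)CC | intermediate
20 | analogue of 18 in which the 9-substituent is 3-oxoprop-1-en-2-yl (2-substituted acrolein) | C=C(OS(=O)(=O)C(F)(F)F)[C@H]1CC[C@]2([C@H](CCCO[Si](C)(C)C(C)(C)C)[C@@H](C(=C)C=O)CC[C@]2(C)O[Si](CC)(CC)CC)[C@H]1O[Si](CC)(CC)CC | intermediate
21 | 1-[(1S,2S,5S,6S,10R)-10-[3-(tert-butyldimethylsilyloxy)propyl]-6-methyl-9-[(Z)-1-oxopropan-2-ylidene]-1,6-bis(triethylsilyloxy)spiro[4.5]decan-2-yl]ethenyl trifluoromethanesulfonate (CHO syn to C10) | C=C(OS(=O)(=O)C(F)(F)F)[C@H]1CC[C@]2([C@H](CCCO[Si](C)(C)C(C)(C)C)/C(=C(/C)C=O)CC[C@]2(C)O[Si](CC)(CC)CC)[C@H]1O[Si](CC)(CC)CC | intermediate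
22 | tert-butyldimethyl(prop-2-yn-1-yloxy)silane | C#CCO[Si](C)(C)C(C)(C)C | starting material
23 | ethyl chloroformate | CCOC(=O)Cl | starting material
24 | lithium acetylide of 22 | [Li]C#CCO[Si](C)(C)C(C)(C)C | intermediate
25 | ethyl 4-(tert-butyldimethylsilyloxy)but-2-ynoate | CCOC(=O)C#CCO[Si](C)(C)C(C)(C)C | intermediate
26 | 5-bromo-2-methylpent-2-ene | CC(C)=CCCBr | starting material
27 | (4-methylpent-3-en-1-yl)magnesium bromide | CC(C)=CCC[Mg]Br | intermediate
28 | (4-methylpent-3-en-1-yl)copper | CC(C)=CCC[Cu] | intermediate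
29 | ethyl (2Z)-3-[(tert-butyldimethylsilyloxy)methyl]-7-methylocta-2,6-dienoate | CCOC(=O)/C=C(\CO[Si](C)(C)C(C)(C)C)CCC=C(C)C | intermediate
30 | (2Z)-3-[(tert-butyldimethylsilyloxy)methyl]-7-methylocta-2,6-dien-1-ol | OC/C=C(\CO[Si](C)(C)C(C)(C)C)CCC=C(C)C | intermediate
31 | (2Z)-3-[(tert-butyldimethylsilyloxy)methyl]-7-methylocta-2,6-dienal | O=C/C=C(\CO[Si](C)(C)C(C)(C)C)CCC=C(C)C | intermediate
32 | (trimethylsilyl)diazomethane | C[Si](C)(C)C=[N+]=[N-] | starting material
33 | lithio(trimethylsilyl)diazomethane | C[Si](C)(C)C([Li])=[N+]=[N-] | intermediate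
34 | tert-butyl{[(2Z)-2-(4-methylpent-3-en-1-yl)pent-2-en-4-yn-1-yl]oxy}dimethylsilane | C#C/C=C(\CO[Si](C)(C)C(C)(C)C)CCC=C(C)C | intermediate
35 | 2-[(1E,3Z)-4-[(tert-butyldimethylsilyloxy)methyl]-8-methylnona-1,3,7-trien-1-yl]-4,4,5,5-tetramethyl-1,3,2-dioxaborolane | CC1(C)OB(/C=C/C=C(\CO[Si](C)(C)C(C)(C)C)CCC=C(C)C)OC1(C)C | intermediate
36 | (2Z)-2-[(1S,2R,5S,6S,10R)-10-[3-(tert-butyldimethylsilyloxy)propyl]-2-[(3E,5Z)-6-[(tert-butyldimethylsilyloxy)methyl]-10-methylundeca-1,3,5,9-tetraen-2-yl]-6-methyl-1,6-bis(triethylsilyloxy)spiro[4.5]decan-9-ylidene]propanal | C=C(/C=C/C=C(\CO[Si](C)(C)C(C)(C)C)CCC=C(C)C)[C@H]1CC[C@]2([C@H](CCCO[Si](C)(C)C(C)(C)C)/C(=C(/C)C=O)CC[C@]2(C)O[Si](CC)(CC)CC)[C@H]1O[Si](CC)(CC)CC | intermediate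
37 | (2Z)-2-[(1S,2R,5S,6S,10R)-1,6-dihydroxy-2-[(3E,5Z)-6-(hydroxymethyl)-10-methylundeca-1,3,5,9-tetraen-2-yl]-10-(3-hydroxypropyl)-6-methylspiro[4.5]decan-9-ylidene]propanal, CNP0249558.2 | C=C(/C=C/C=C(\CO)CCC=C(C)C)[C@H]1CC[C@]2([C@H](CCCO)/C(=C(/C)C=O)CC[C@]2(C)O)[C@H]1O | target

**Step count and risks**
Total step count: 20. Longest linear sequence: 14 steps (1, 2, 4–13, 19, 20, from carvone).

The three steps most likely to fail are steps 4, 9 and 13.

The Wittig olefination of step 4 must attack a ketone flanked by an oxirane carbon and a branched carbon, and the facial outcome of the Claisen step rests on the enol ether it delivers. The fallback sets out from enone 4, whose carbonyl is less hindered. Ylide 8 converts it into the dienyl allyl ether F1, which is heated to the quaternary dienyl aldehyde F2 (Claisen, allyl anti to the C6 chain). NaBH4 gives the homoallylic alcohol F3, and tBuOOH/VO(acac)2 epoxidises the ring alkene on the face of the directing CH2OH to the epoxy alcohol F4. LiBHEt3 then opens the oxirane, and the sequence comes back to the route at diol 11.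

The reductive aldol of step 9 may suffer from competing reduction of the aldehyde, protonation of the copper enolate by the free tertiary alcohol, or the wrong facial sense. The fallback sets out from diol 11 and separates the events. Cross-metathesis with 13 gives the enone diol F5, conjugate reduction ([(Ph3P)CuH]6 cat., PhSiH3) gives the keto diol F6, and TEMPO/PhI(OAc)2 gives the keto aldehyde F7. The ring is then closed by a reversible MgBr2·OEt2/iPr2NEt soft-enolisation aldol, in which magnesium bridging the three oxygens selects the all-cis ketol; it comes back to the route at 15.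

The isomerisation of step 13 must move a 1,1-disubstituted alkene into a tetrasubstituted position next to an enol triflate, and the geometry relies on the steric argument given. The fallback sets out from acrolein 20. Conjugate reduction with [(Ph3P)CuH]6 gives the saturated α-methyl aldehyde F8, and bromination of its trimethylsilyl enol ether with N-bromosuccinimide gives the α-bromo aldehyde F9. Dehydrobromination with Li2CO3/LiBr in DMF at 100 °C (Zaitsev elimination under equilibrating conditions) comes back to the route at 21.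

**Further compounds**
F1 | step 4 | allyl enol ether of 4, (5S,6R)-configured 1-[(allyloxy)methylidene]cyclohex-2-ene, E/Z mixture | CC1=CC[C@H](C(C)=C)[C@@H](CCCO[Si](C)(C)C(C)(C)C)C1=COCC=C
F2 | step 4 | 1-allyl-6-[3-(tert-butyldimethylsilyloxy)propyl]-2-methyl-5-(prop-1-en-2-yl)cyclohex-2-ene-1-carbaldehyde (allyl trans to the C6 chain) | CC1=CC[C@H](C(C)=C)[C@@H](CCCO[Si](C)(C)C(C)(C)C)[C@]1(C=O)CC=C
F3 | step 4 | primary alcohol from F2 | CC1=CC[C@H](C(C)=C)[C@@H](CCCO[Si](C)(C)C(C)(C)C)[C@]1(CO)CC=C
F4 | step 4 | epoxy alcohol (10 with CH2OH in place of CHO) | C[C@]12O[C@H]1C[C@H](C(C)=C)[C@@H](CCCO[Si](C)(C)C(C)(C)C)[C@]2(CO)CC=C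
F5 | step 9 | enone diol (11 with (2E)-4-oxopent-2-en-1-yl in place of allyl) | C[C@]1(O)CC[C@H](C(C)=C)[C@@H](CCCO[Si](C)(C)C(C)(C)C)[C@]1(CO)C/C=C/C(C)=O
F6 | step 9 | keto diol (F5 with the C=C bond saturated) | C[C@]1(O)CC[C@H](C(C)=C)[C@@H](CCCO[Si](C)(C)C(C)(C)C)[C@]1(CO)CCCC(C)=O
F7 | step 9 | keto aldehyde (14 with the C=C bond saturated) | C[C@]1(O)CC[C@H](C(C)=C)[C@@H](CCCO[Si](C)(C)C(C)(C)C)[C@]1(C=O)CCCC(C)=O
F8 | step 13 | saturated aldehyde (20 with 1-oxopropan-2-yl at C9, epimer mixture at the new CH) | C=C(OS(=O)(=O)C(F)(F)F)[C@H]1CC[C@]2([C@H](CCCO[Si](C)(C)C(C)(C)C)[C@@H](C(C)C=O)CC[C@]2(C)O[Si](CC)(CC)CC)[C@H]1O[Si](CC)(CC)CC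
F9 | step 13 | α-bromo aldehyde (F8 with Br on the aldehyde α-carbon, epimer mixture) | C=C(OS(=O)(=O)C(F)(F)F)[C@H]1CC[C@]2([C@H](CCCO[Si](C)(C)C(C)(C)C)[C@@H](C(C)(Br)C=O)CC[C@]2(C)O[Si](CC)(CC)CC)[C@H]1O[Si](CC)(CC)CC
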